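Take Friday's and Thursday's runs from 2.50 h onward, where X and E stay flat within the scatter, and replace each curve by its mean.

| setting | Friday's | Thursday's | flask |
|---|---|---|---|
| D | 0.14 M | 0.22 M | 0.10 M |
| G | 2 equiv (in portions, 4) | 2 equiv (in portions, 4) | 2.00 equiv (in portions, 4) |
| remark | run made earlier; portions every 10 s | run made earlier; portions every 10 s | the portions of G follow each other after 10 s, the first at the start |
| time |  |  | 15 h |

- Friday's (time / h: X / %, E / %): 0.500: 30.3, 2.1; 1.33: 69.6, 4.3; 2.50: 94.5, 5.8; 4.00: 93.1, 4.1; 5.00: 95.4, 5.2; 8.00: 93.0, 4.5; 10.0: 94.8, 4.6
- Thursday's (time / h: X / %, E / %): 0.500: 29.5, 1.8; 1.33: 66.1, 2.5; 2.50: 93.0, 5.4; 4.00: 94.2, 5.2; 5.00: 94.8, 5.7; 8.00: 93.4, 4.1; 10.0: 92.9, 5.7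

(readings scatter by 1 percentage point)

- in percentages every species weighs as the D in it: one E counts as two
- at the start none of D is in solution
- a reading or a percentage of X counts all its forms, free or not

- how much X there is at 15 h, in percent of the D charged
- how much E there is at 15 h, in percent of the D charged

Divide the summed E by the summed X, both in percent of the D charged. Friday's plateau gives 0.0514, Thursday's gives 0.0557, and both together give 0.0536. Call this last ratio the plateau split, a selectivity factor.

Now turn the question round and ask what would have to be true for this flask to come out differently: the split would have to change with the loading, and the plainest case is a split in proportion to it. Thursday's would then stand at 0.0808, but its reading is less than that, and I take the gap of 0.00430 between the runs as the error of the mean. So keep the split at 0.10 M, and let X and E share the charge. My reckoning then gives 94.9% X and 5.09% E.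

The forecast says 94.4% X and 4.7% E: “This fits dissolved D being held near a fixed level, for instance by solubility.” Its E is lower than mine.

The flask gives 94.6% X and 5.43% E at 15 h, a split of 0.0574, and the forecast stands within its margins.

    J + G → Z (k = 0.0160 /M/s)
    Z → X (k = 0.150 /s)
    J + Z → E (k = 0.760 /M/s)
    D ⇌ J, rate k4*(cs4 - [J]) while solid is left; crystals form when [J] > cs4 (solubility = 6.00 mM, k = 0.0940 /s)
    Q ⇌ X, rate k5*(cs5 - [X]) while solid is left; crystals form when [X] > cs5 (solubility = 0.0760 M, k = 0.0860 /s)

In the flask at 0.727 h, Z is used 34 times as fast by the step to X as by J + Z to E, and since one E counts as two, E is then forming at 0.0588 of the rate of X. The same flask with 0.500 equiv of G holds 48.3% X at 15 h, on which the plateau split gives 2.59% E, and that neighbour holds 2.92% E.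

The earlier runs and the new flask stem from a simulated flask with constants of no real substance; scatter was added.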